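**Retrosynthetic overview**

- The plan rests on ring C (the pyran ring): O1–C8a–C4a–C4 is read as the heterodiene of a ring A ortho-quinone methide, and C2–C3 as an E alkene whose trans aryl and heteroatom substituents become the 2,3-trans pair.
- Key disconnection: C3–C4 and O1–C2, by an acid-catalysed inverse-demand oxa-Diels–Alder reaction of the quinone methide with an (E)-2-arylvinylboron dienophile. Boron at C3 is the latent 3-OH (C–B to C–O with retention).
- Dienophile from 5-iodovanillin: demethylation, silylation, Negishi geranylation, boron-Wittig olefination, boronic acid, diazaborinone mask with N–H donors. Diene precursor from 2,4,6-trihydroxybenzaldehyde: bis-silylation, borohydride reduction.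
- Rings A and B are bought; ring C is the only ring formed (step 9). Oxidation at boron and removal of four silyl ethers end the route.

Key step: step 9

Remark on the chemistry: boron enters the cycloaddition as its anthranilamide-derived diazaborinone, not as the free boronic acid. A free B(OH)2 group would esterify the 1,3-diol of the salicyl alcohol and, once bound to O1, pass its alkenyl group to C4 with loss of boron (Petasis-type shift). The mask keeps two N–H donors for the catalyst and is opened by aqueous base during the oxidation.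

Abbreviations: TBS = tert-butyldimethylsilyl; geranyl = (2E)-3,7-dimethylocta-2,6-dien-1-yl; flavan numbering is used for the chroman core.

**Route**

Step 1
Reactants: 1 5-iodovanillin
Product: 2 3,4-dihydroxy-5-iodobenzaldehyde
Conditions: BBr3, CH2Cl2, −78 °C to rt; then H2O
Reagents that add atoms: none
Why: Lewis acid ether cleavage, in which BBr3 binds the methoxy oxygen and bromide removes the methyl group by SN2 while the aldehyde and the aryl iodide stay inert.

Step 2
Reactants: 2 3,4-dihydroxy-5-iodobenzaldehyde
Product: 3 3,4-bis(TBS-oxy)-5-iodobenzaldehyde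
Conditions: TBSCl, imidazole, DMF, rt
Reagents that add atoms: tert-butyldimethylsilyl chloride, CC(C)(C)[Si](C)(C)Cl
Why: Imidazole-promoted silylation of both phenols, a standard protection that should survive the later organozinc, lithium amide and acid-catalysed steps.

Step 3
Reactants: 3 3,4-bis(TBS-oxy)-5-iodobenzaldehyde; 4 geranyl bromide
Product: 6 3,4-bis(TBS-oxy)-5-geranylbenzaldehyde, via arylzinc iodide 5 (not isolated)
Conditions: Zn dust, LiCl, THF, 25–40 °C; solution decanted from excess Zn; then 4, Pd(PPh3)4 (3 mol%), THF, 0 °C to rt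
Reagents that add atoms: none
Why: Negishi coupling, in which LiCl-assisted zinc insertion into the aryl–iodine bond tolerates the aldehyde and cannot trigger a silyl shift from oxygen to carbon, and the arylzinc couples through a syn-π-allylpalladium species at its unsubstituted terminus, so the linear E-geranyl arene should result.

Step 4
Reactants: 6 3,4-bis(TBS-oxy)-5-geranylbenzaldehyde; 7 bis(pinacolatoboryl)methane
Product: 9 (E)-2-[3,4-bis(TBS-oxy)-5-geranylphenyl]ethenylboronic acid pinacol ester, via lithiated bis(boryl)methane 8 (not isolated)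
Conditions: lithium 2,2,6,6-tetramethylpiperidide, 7, THF, 0 °C; then 6, −78 °C to rt
Reagents that add atoms: none
Why: Boron-Wittig olefination, in which the α-lithio geminal bis(boronate) adds to the aldehyde and the β-oxido boronate loses B–O in a syn elimination from the less crowded adduct, which should give the E-alkenyl boronate.

Step 5
Reactants: 9 (E)-2-[3,4-bis(TBS-oxy)-5-geranylphenyl]ethenylboronic acid pinacol ester
Product: 10 (E)-2-[3,4-bis(TBS-oxy)-5-geranylphenyl]ethenylboronic acid
Conditions: NaIO4, NH4OAc, acetone/H2O, rt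
Reagents that add atoms: water, O
Why: Oxidative pinacol cleavage, in which periodate destroys the liberated diol and so pulls the hydrolysis of the boronic ester to the free acid at neutral pH, which aryl silyl ethers and isolated alkenes tolerate.

Step 6
Reactants: 10 (E)-2-[3,4-bis(TBS-oxy)-5-geranylphenyl]ethenylboronic acid
Product: 11 2-[(E)-2-{3,4-bis(TBS-oxy)-5-geranylphenyl}ethenyl]-2,3-dihydro-1H-1,3,2-benzodiazaborinin-4-one
Conditions: anthranilamide, toluene, 4 Å molecular sieves, 80 °C
Reagents that add atoms: anthranilamide (2-aminobenzamide), NC(=O)c1ccccc1N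
Why: Condensation of a boronic acid with 2-aminobenzamide closes the six-membered diazaborinone with loss of water, which removes the B–OH groups and the Lewis acidity of boron but keeps two N–H donors.

Step 7
Reactants: 12 2,4,6-trihydroxybenzaldehyde
Product: 13 2-hydroxy-4,6-bis(TBS-oxy)benzaldehyde
Conditions: TBSCl (2.05 equiv), imidazole, DMF/CH2Cl2, 0 °C
Reagents that add atoms: tert-butyldimethylsilyl chloride, CC(C)(C)[Si](C)(C)Cl
Why: Selective silylation, in which the 4-OH and one ortho OH react while the remaining ortho OH is held by a hydrogen bond to the formyl oxygen and should stay free.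

Step 8
Reactants: 13 2-hydroxy-4,6-bis(TBS-oxy)benzaldehyde
Product: 14 2-(hydroxymethyl)-3,5-bis(TBS-oxy)phenol
Conditions: NaBH4, THF/EtOH, −10 °C; pH 7 phosphate buffer; used crude without delay
Reagents that add atoms: none
Why: Borohydride reduction of the aldehyde to the benzylic alcohol, with low temperature and a neutral quench chosen to prevent silyl migration to the new alkoxide and premature ionisation.

Step 9
Reactants: 14 2-(hydroxymethyl)-3,5-bis(TBS-oxy)phenol; 11 2-[(E)-2-{3,4-bis(TBS-oxy)-5-geranylphenyl}ethenyl]-2,3-dihydro-1H-1,3,2-benzodiazaborinin-4-one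
Product: 16 (2S,3S)-2,3-trans-5,7-bis(TBS-oxy)-2-[3,4-bis(TBS-oxy)-5-geranylphenyl]chroman-3-yl diazaborinone, via ortho-quinone methide 15 (not isolated)
Conditions: 3,3'-bis(2,4,6-triisopropylphenyl)-1,1'-binaphthyl-2,2'-diyl hydrogen phosphate (10 mol%, one enantiomer, chosen for (2S,3S)-16), 5 Å molecular sieves, toluene, −20 °C; 14 (1.2 equiv) added slowly to 11
Reagents that add atoms: none
Why: Proposed new method: the phosphoric acid ionises 14 with loss of water to the ortho-quinone methide 15, stays hydrogen-bonded to its O1 and takes an N–H of the diazaborinone of 11 with its phosphoryl oxygen, and the heterodiene O1=C8a–C4a=C4 then adds to the E alkene suprafacially in a concerted but asynchronous inverse-demand oxa-Diels–Alder reaction in which C3–C4 runs ahead of O1–C2. The closest known reaction type is the chiral phosphoric acid-catalysed (4+2) cycloaddition of in situ ortho-quinone methides with styrenes that carry an O–H or N–H donor, next to thermal quinone methide–styrene flavan syntheses; an alkenylboron dienophile that keeps its boron has not been shown. Ring C is closed by this intermolecular (4+2) addition, the two-carbon unit C2–C3 being joined to C4 and O1 in one operation. The cationic character that builds up at C2 is stabilised by the para silyloxy group of ring B and by the adjacent C3–B bond, so aryl ends at C2 and boron at C3, and the trans relation of C2 and C3 is the E geometry of 11 carried through the suprafacial addition (a stepwise ion-pair closure would lead to the same diequatorial ring). Because C4 is a CH2 group, the absolute configuration at C2 and C3 depends only on which alkene face meets the catalyst-bound quinone methide, which the chiral pocket decides; the sense of induction is to be established by experiment. The step needs boron to stay on C3 and the quinone methide to prefer this alkene over the geranyl alkenes and the ring A carbons: the diazaborinone offers no B–OH to esterify 14 and no Lewis acidic boron for an alkenyl shift to C4, the para oxygen and the catalyst-binding N–H make the styrene the fastest π-nucleophile, and bulky silyl ethers flank both free ring A positions.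

Step 10
Reactants: 16 (2S,3S)-2,3-trans-5,7-bis(TBS-oxy)-2-[3,4-bis(TBS-oxy)-5-geranylphenyl]chroman-3-yl diazaborinone
Product: 17 (2R,3S)-5,7-bis(TBS-oxy)-2-[3,4-bis(TBS-oxy)-5-geranylphenyl]chroman-3-ol
Conditions: NaBO3·4H2O, THF/H2O, 0 °C to rt
Reagents that add atoms: sodium perborate (tetrahydrate), [Na+].[O-]OB=O
Why: Oxidation of the carbon–boron bond, in which aqueous base opens the B–N ring, perborate adds to boron and C3 shifts from boron to oxygen with retention, so the 2,3-trans relation is kept and C3 becomes the (S)-carbinol.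

Step 11
Reactants: 17 (2R,3S)-5,7-bis(TBS-oxy)-2-[3,4-bis(TBS-oxy)-5-geranylphenyl]chroman-3-ol
Product: 18 (2R,3S)-2-(3,4-dihydroxy-5-geranylphenyl)chroman-3,5,7-triol
Conditions: HF·pyridine, pyridine, THF, 0 °C to rt, argon
Reagents that add atoms: none
Why: Fluoride-driven cleavage of the four aryl silyl ethers under pyridine buffering, which should leave the geranyl alkenes and both stereocentres of the acid- and base-sensitive flavan-3-ol untouched.

**Compound list**

1 | 5-iodovanillin (4-hydroxy-3-iodo-5-methoxybenzaldehyde) | COc1cc(C=O)cc(I)c1O | starting material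
2 | 3,4-dihydroxy-5-iodobenzaldehyde | O=Cc1cc(O)c(O)c(I)c1 | intermediate
3 | 3,4-bis(tert-butyldimethylsilyloxy)-5-iodobenzaldehyde | O=Cc1cc(O[Si](C)(C)C(C)(C)C)c(O[Si](C)(C)C(C)(C)C)c(I)c1 | intermediate
4 | geranyl bromide, (2E)-1-bromo-3,7-dimethylocta-2,6-diene | CC(C)=CCC/C(C)=C/CBr | starting material
5 | [2,3-bis(tert-butyldimethylsilyloxy)-5-formylphenyl]zinc iodide (LiCl complex in THF, not isolated) | O=Cc1cc(O[Si](C)(C)C(C)(C)C)c(O[Si](C)(C)C(C)(C)C)c([Zn]I)c1 | intermediate
6 | 3,4-bis(tert-butyldimethylsilyloxy)-5-[(2E)-3,7-dimethylocta-2,6-dien-1-yl]benzaldehyde | CC(C)=CCC/C(C)=C/Cc1cc(C=O)cc(O[Si](C)(C)C(C)(C)C)c1O[Si](C)(C)C(C)(C)C | intermediate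
7 | bis(pinacolatoboryl)methane, bis(4,4,5,5-tetramethyl-1,3,2-dioxaborolan-2-yl)methane | CC1(C)OB(CB2OC(C)(C)C(C)(C)O2)OC1(C)C | starting material
8 | lithio-bis(4,4,5,5-tetramethyl-1,3,2-dioxaborolan-2-yl)methane (not isolated) | [Li]C(B1OC(C)(C)C(C)(C)O1)B1OC(C)(C)C(C)(C)O1 | intermediate
9 | 2-[(E)-2-{3,4-bis(tert-butyldimethylsilyloxy)-5-[(2E)-3,7-dimethylocta-2,6-dien-1-yl]phenyl}ethenyl]-4,4,5,5-tetramethyl-1,3,2-dioxaborolane | CC(C)=CCC/C(C)=C/Cc1cc(/C=C/B2OC(C)(C)C(C)(C)O2)cc(O[Si](C)(C)C(C)(C)C)c1O[Si](C)(C)C(C)(C)C | intermediate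
10 | (E)-2-{3,4-bis(tert-butyldimethylsilyloxy)-5-[(2E)-3,7-dimethylocta-2,6-dien-1-yl]phenyl}ethenylboronic acid | CC(C)=CCC/C(C)=C/Cc1cc(/C=C/B(O)O)cc(O[Si](C)(C)C(C)(C)C)c1O[Si](C)(C)C(C)(C)C | intermediate
11 | 2-[(E)-2-{3,4-bis(tert-butyldimethylsilyloxy)-5-[(2E)-3,7-dimethylocta-2,6-dien-1-yl]phenyl}ethenyl]-2,3-dihydro-1H-1,3,2-benzodiazaborinin-4-one | CC(C)=CCC/C(C)=C/Cc1cc(/C=C/B2NC(=O)c3ccccc3N2)cc(O[Si](C)(C)C(C)(C)C)c1O[Si](C)(C)C(C)(C)C | intermediate
12 | 2,4,6-trihydroxybenzaldehyde | O=Cc1c(O)cc(O)cc1O | starting material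
13 | 2-hydroxy-4,6-bis(tert-butyldimethylsilyloxy)benzaldehyde | O=Cc1c(O)cc(O[Si](C)(C)C(C)(C)C)cc1O[Si](C)(C)C(C)(C)C | intermediate
14 | 2-(hydroxymethyl)-3,5-bis(tert-butyldimethylsilyloxy)phenol | OCc1c(O)cc(O[Si](C)(C)C(C)(C)C)cc1O[Si](C)(C)C(C)(C)C | intermediate
15 | 3,5-bis(tert-butyldimethylsilyloxy)-6-methylidenecyclohexa-2,4-dien-1-one (ortho-quinone methide, not isolated) | C=C1C(=O)C=C(O[Si](C)(C)C(C)(C)C)C=C1O[Si](C)(C)C(C)(C)C | intermediate
16 | 2-[(2S,3S)-5,7-bis(tert-butyldimethylsilyloxy)-2-{3,4-bis(tert-butyldimethylsilyloxy)-5-[(2E)-3,7-dimethylocta-2,6-dien-1-yl]phenyl}-3,4-dihydro-2H-chromen-3-yl]-2,3-dihydro-1H-1,3,2-benzodiazaborinin-4-one (2,3-trans; same spatial arrangement as the target, descriptors differ because boron ranks below carbon) | CC(C)=CCC/C(C)=C/Cc1cc([C@H]2Oc3cc(O[Si](C)(C)C(C)(C)C)cc(O[Si](C)(C)C(C)(C)C)c3C[C@@H]2B4NC(=O)c5ccccc5N4)cc(O[Si](C)(C)C(C)(C)C)c1O[Si](C)(C)C(C)(C)C | intermediate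
17 | (2R,3S)-5,7-bis(tert-butyldimethylsilyloxy)-2-{3,4-bis(tert-butyldimethylsilyloxy)-5-[(2E)-3,7-dimethylocta-2,6-dien-1-yl]phenyl}-3,4-dihydro-2H-chromen-3-ol (2,3-trans) | CC(C)=CCC/C(C)=C/Cc1cc([C@H]2Oc3cc(O[Si](C)(C)C(C)(C)C)cc(O[Si](C)(C)C(C)(C)C)c3C[C@@H]2O)cc(O[Si](C)(C)C(C)(C)C)c1O[Si](C)(C)C(C)(C)C | intermediate
18 | (2R,3S)-2-{3,4-dihydroxy-5-[(2E)-3,7-dimethylocta-2,6-dien-1-yl]phenyl}-3,4-dihydro-2H-chromene-3,5,7-triol (CID44420736) | CC(C)=CCC/C(C)=C/Cc1cc([C@H]2Oc3cc(O)cc(O)c3C[C@@H]2O)cc(O)c1O | target

**Step count and risks**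

Total step count: 11. Longest linear sequence: 9 steps (steps 1–6, 9, 10, 11).

Steps most likely to fail:

1. Step 9 (Proposed new method). What may go wrong:
   - exchange of the boron mask with the diol of 14 under acid, followed by transfer of the alkenyl group from boron to C4 with loss of boron;
   - Friedel–Crafts self-alkylation of the quinone methide by ring A carbons, leading to oligomers;
   - poor discrimination of the two alkene faces.

   Fallback with known chemistry, setting out from 13 and 10 and coming back at 17. An amine-catalysed Petasis condensation of salicylaldehyde 13 with alkenylboronic acid 10 (dibenzylamine, toluene, 80 °C), followed in the same flask by loss of the amine and oxa-6π electrocyclisation, should give the racemic 2-aryl-2H-chromene F1. A copper-catalysed enantioselective borylation–protonation of its styrenic C3=C4 bond (bis(pinacolato)diboron, CuCl, a chiral bisphosphine such as 1,2-bis(2,5-diphenylphospholano)ethane, NaOt-Bu, MeOH, THF) is then run as a kinetic resolution. It should add boron to C3 anti to the C2 aryl group of the matched enantiomer and give the (2S,3S)-trans pinacol boronate F2, the other enantiomer of F1 being left behind. F2 is oxidised with NaBO3·4H2O as in step 10 to give 17.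

2. Step 8. What may go wrong:
   - ionisation of the very electron-rich salicyl alcohol to the quinone methide during concentration or chromatography, with self-alkylation;
   - migration of a silyl group from the ortho oxygen to the benzylic alkoxide.

   Fallback, setting out from 13 and coming back at 14. The reduction is run as in step 8 and the crude alcohol is condensed at once with phenylboronic acid (toluene, MgSO4, rt) to the cyclic phenylboronate F3. In F3 both hydroxyl groups are tied up in a neutral ring that can be purified and stored. Shortly before step 9, F3 is opened by ester exchange with pinacol (1 equiv, toluene, 5 Å molecular sieves, no acid present). This should release 14 in solution beside inert phenylboronic acid pinacol ester, and the solution is fed directly into step 9.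

3. Step 3. What may go wrong:
   - sluggish zinc insertion next to the bulky silyloxy group;
   - carbonyl addition by allylzinc formed from traces of zinc metal;
   - allylic transposition on palladium.

   Fallback, setting out from 3 and coming back at 6. The aldehyde is masked as the dimethyl acetal F4 (trimethyl orthoformate, pyridinium p-toluenesulfonate, MeOH). Iodine–magnesium exchange (i-PrMgCl·LiCl, THF, −20 to 0 °C) should give the aryl Grignard reagent F5, at which no silyl shift from oxygen to carbon is expected. F5 is allylated with 4 under copper catalysis (Li2CuCl4, 5 mol%, THF, −20 °C; substitution at the primary allylic carbon) to the geranylated acetal F6. Mild hydrolysis (pyridinium p-toluenesulfonate, acetone/H2O) returns 6.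

Further compounds
F1 | step 9 | racemic 5,7-bis(tert-butyldimethylsilyloxy)-2-{3,4-bis(tert-butyldimethylsilyloxy)-5-[(2E)-3,7-dimethylocta-2,6-dien-1-yl]phenyl}-2H-chromene | CC(C)=CCC/C(C)=C/Cc1cc(C2C=Cc3c(O[Si](C)(C)C(C)(C)C)cc(O[Si](C)(C)C(C)(C)C)cc3O2)cc(O[Si](C)(C)C(C)(C)C)c1O[Si](C)(C)C(C)(C)C
F2 | step 9 | 2-[(2S,3S)-5,7-bis(tert-butyldimethylsilyloxy)-2-{3,4-bis(tert-butyldimethylsilyloxy)-5-[(2E)-3,7-dimethylocta-2,6-dien-1-yl]phenyl}-3,4-dihydro-2H-chromen-3-yl]-4,4,5,5-tetramethyl-1,3,2-dioxaborolane (2,3-trans) | CC(C)=CCC/C(C)=C/Cc1cc([C@H]2Oc3cc(O[Si](C)(C)C(C)(C)C)cc(O[Si](C)(C)C(C)(C)C)c3C[C@@H]2B4OC(C)(C)C(C)(C)O4)cc(O[Si](C)(C)C(C)(C)C)c1O[Si](C)(C)C(C)(C)C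
F3 | step 8 | 5,7-bis(tert-butyldimethylsilyloxy)-2-phenyl-4H-1,3,2-benzodioxaborinine | CC(C)(C)[Si](C)(C)Oc1cc(O[Si](C)(C)C(C)(C)C)c2COB(c3ccccc3)Oc2c1
F4 | step 3 | 1-(dimethoxymethyl)-3,4-bis(tert-butyldimethylsilyloxy)-5-iodobenzene | COC(OC)c1cc(O[Si](C)(C)C(C)(C)C)c(O[Si](C)(C)C(C)(C)C)c(I)c1
F5 | step 3 | [2,3-bis(tert-butyldimethylsilyloxy)-5-(dimethoxymethyl)phenyl]magnesium chloride | COC(OC)c1cc(O[Si](C)(C)C(C)(C)C)c(O[Si](C)(C)C(C)(C)C)c([Mg]Cl)c1
F6 | step 3 | 1-(dimethoxymethyl)-3,4-bis(tert-butyldimethylsilyloxy)-5-[(2E)-3,7-dimethylocta-2,6-dien-1-yl]benzene | CC(C)=CCC/C(C)=C/Cc1cc(C(OC)OC)cc(O[Si](C)(C)C(C)(C)C)c1O[Si](C)(C)C(C)(C)C
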